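**Retrosynthetic overview**
1. The (5S)-carbinol is set last, by catalyst-controlled transfer hydrogenation of the C5 ketone of the bicyclic 4,5-dione. The (Z)-alkene is bought in with (Z)-hexadec-11-en-1-ol.
2. Ring B is cut at C5–C6 and C7–C8. An anionic formal [4+2] (vinylogous Michael addition, then Dieckmann closure of C5–C6) joins a monocyclic methyl 2-methyl-4-pyrone-3-carboxylate to tert-butyl acrylate. The tert-butyl ester left on C6 is a temporary activating group, removed by acidolysis and decarboxylation.
3. Enabling feature: in ring A (γ-pyrone O1–C2–C3–C4–C4a–C8a), C8 sits on C8a and C5 on the adjacent C4a. C8–H is acidified vinylogously through C8a=C4a by both C4=O and the C5 carbonyl, so the flat pyrone acts like an o-toluate, with C8 as nucleophile and C5 as electrophile.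
4. Ring A is cut at C4–C4a and O1–C8a. It comes from an acylketene (released from a 6-alkyl-dioxinone) and the pyrrolidine enamine of methyl acetoacetate. The dioxinone comes from γ-alkylation of 2,2,6-trimethyl-1,3-dioxin-4-one with (Z)-hexadec-11-enyl iodide.
5. Order of ring formation: ring A (step 4), then ring B (step 5).

Key step: step 5

Remark: chromene numbering (O1, C2–C4, C4a, C5–C8, C8a) is used for the bicyclic compounds and, by anticipation, for the same atoms in their precursors. Compounds 13 and 14 are written as their C5-enol tautomers, which carry no labile C6 centre.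

Step 1
Reactants: 1 (Z)-hexadec-11-en-1-ol
Product: 2 (Z)-16-iodohexadec-5-ene
Conditions: I2, PPh3, imidazole, CH2Cl2, 0 °C to rt
Reagents that add atoms: iodine, II
Why: Appel-type iodination displaces the oxyphosphonium ion of the primary alcohol by SN2 under neutral conditions that leave the remote Z-alkene untouched.

Step 2
Reactants: 3 2,2,6-trimethyl-4H-1,3-dioxin-4-one; 2 (Z)-16-iodohexadec-5-ene
Product: 5 6-[(Z)-heptadec-12-en-1-yl]-2,2-dimethyl-4H-1,3-dioxin-4-one, via lithium dienolate 4 (not isolated)
Conditions: LiN(iPr)2, THF–DMPU, −78 °C; then 2, −78 °C to rt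
Reagents that add atoms: none
Why: Vinylogous (γ-selective) enolate alkylation with a primary iodide adds the one carbon that turns the C16 chain into the C17 side chain and stores C2–C4 of ring A as a masked acylketene.

Step 3
Reactants: 6 methyl acetoacetate
Product: 7 methyl (E)-3-(pyrrolidin-1-yl)but-2-enoate
Conditions: pyrrolidine, toluene, Dean–Stark, reflux
Reagents that add atoms: pyrrolidine, C1CCNC1
Why: Enamine condensation of a β-keto ester with a secondary amine under azeotropic water removal should give the conjugated E-enamino ester, a nucleophilic C4a=C8a unit that already carries C5 (ester) and C8 (methyl).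

Step 4
Reactants: 5 6-[(Z)-heptadec-12-en-1-yl]-2,2-dimethyl-4H-1,3-dioxin-4-one (2 equiv); 7 methyl (E)-3-(pyrrolidin-1-yl)but-2-enoate
Product: 9 methyl 6-[(Z)-heptadec-12-en-1-yl]-2-methyl-4-oxo-4H-pyran-3-carboxylate, via acylketene 8 (not isolated)
Conditions: toluene, 110 °C
Reagents that add atoms: none
Why: Retro-hetero-Diels–Alder loss of acetone releases acylketene 8, which acylates the enamine carbon (C4–C4a), after which the enol oxygen adds to C8a and pyrrolidine leaves (the known γ-pyrone synthesis from enamines and acylketenes or diketene); the polarity of both partners fixes the regiochemistry, and the second equivalent of 8 binds the liberated amine.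

Step 5
Reactants: 9 methyl 6-[(Z)-heptadec-12-en-1-yl]-2-methyl-4-oxo-4H-pyran-3-carboxylate; 10 tert-butyl acrylate
Product: 13 tert-butyl 2-[(Z)-heptadec-12-en-1-yl]-5-hydroxy-4-oxo-7,8-dihydro-4H-chromene-6-carboxylate, via lithium dienolate 11 (not isolated), via Michael adduct enolate 12 (not isolated)
Conditions: LiN(SiMe3)2 (1.1 equiv), THF, −78 °C; then 10 (1.05 equiv), −78 °C to 0 °C; then 1 M HCl
Reagents that add atoms: none
Why: LiN(SiMe3)2 should deprotonate only the C8 methyl group, because it alone is conjugated through C8a=C4a with both C4=O and the C5 ester carbonyl (the side-chain CH2 on C2 feels C4=O only), giving the 2-methylene-2H-pyran-4-olate 11, an o-toluate-type anion. Its exocyclic carbon adds 1,4 to tert-butyl acrylate (C7–C8 bond) with recovery of the pyrone π-system, and the ester enolate 12 attacks the neighbouring C5 methyl ester in a 6-(enolexo)-exo-trig Dieckmann closure that forms the C5–C6 bond and ring B. The expelled methoxide deprotonates the β-keto ester, which makes the sequence irreversible with a single equivalent of base and shields the product from further Michael addition. The closest known reaction type is the tandem Michael–Dieckmann (Staunton–Weinreb) annulation of o-toluates and 2-methylnicotinates with acrylates. No permanent stereocentre is created, since 13 is an enol and C6 is cleared in step 6. The step needs site selectivity (C8 against the side-chain CH2), 1,4- against 1,2-addition, and cyclisation faster than a second Michael addition or acrylate oligomerisation; these are secured by the doubly activated soft anion, the bulky tert-butyl ester (which also resists methoxide exchange), the coplanar ortho placement of C5 on ring A, and one equivalent of acrylate at low temperature.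

Step 6
Reactants: 13 tert-butyl 2-[(Z)-heptadec-12-en-1-yl]-5-hydroxy-4-oxo-7,8-dihydro-4H-chromene-6-carboxylate
Product: 15 2-[(Z)-heptadec-12-en-1-yl]-7,8-dihydro-4H-chromene-4,5(6H)-dione, via β-keto acid 14 (not isolated)
Conditions: CF3CO2H, CH2Cl2, 0 °C to rt; then toluene, 80 °C
Reagents that add atoms: none
Why: Acidolysis of the tert-butyl ester (E1 loss of isobutene) followed by thermal β-keto acid decarboxylation removes the activating group under conditions that isolated Z-alkenes of lipid chains and γ-pyrones routinely tolerate.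

Step 7
Reactants: 15 2-[(Z)-heptadec-12-en-1-yl]-7,8-dihydro-4H-chromene-4,5(6H)-dione
Product: 16 (5S)-2-[(Z)-heptadec-12-en-1-yl]-5-hydroxy-5,6,7,8-tetrahydro-4H-chromen-4-one
Conditions: RuCl[(S,S)-TsDPEN](p-cymene) (1 mol %), HCO2H–Et3N, EtOAc, 30 °C
Reagents that add atoms: none
Why: In this Noyori–Ikariya asymmetric transfer hydrogenation the (S,S)-catalyst should place the flat pyrone side of the ketone under the η6-arene (CH/π contact, as with 1-tetralone) and deliver hydride to the Re face of C5=O, setting 5S, while the vinylogous-ester C4=O and the isolated alkene are not reduced.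

**Compound list**
1 | (Z)-hexadec-11-en-1-ol | CCCC/C=C\CCCCCCCCCCO | starting material
2 | (Z)-16-iodohexadec-5-ene | CCCC/C=C\CCCCCCCCCCI | intermediate
3 | 2,2,6-trimethyl-4H-1,3-dioxin-4-one | CC1=CC(=O)OC(C)(C)O1 | starting material
4 | lithium dienolate of 3 (lithium 2,2-dimethyl-6-methylene-6H-1,3-dioxin-4-olate) | [Li+].C=C1C=C([O-])OC(C)(C)O1 | intermediate
5 | 6-[(Z)-heptadec-12-en-1-yl]-2,2-dimethyl-4H-1,3-dioxin-4-one | CCCC/C=C\CCCCCCCCCCCC1=CC(=O)OC(C)(C)O1 | intermediate
6 | methyl acetoacetate | CC(=O)CC(=O)OC | starting material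
7 | methyl (E)-3-(pyrrolidin-1-yl)but-2-enoate | C/C(=C\C(=O)OC)N1CCCC1 | intermediate
8 | acylketene, (15Z)-icosa-1,15-diene-1,3-dione | CCCC/C=C\CCCCCCCCCCCC(=O)C=C=O | intermediate
9 | methyl 6-[(Z)-heptadec-12-en-1-yl]-2-methyl-4-oxo-4H-pyran-3-carboxylate | CCCC/C=C\CCCCCCCCCCCc1cc(=O)c(C(=O)OC)c(C)o1 | intermediate
10 | tert-butyl acrylate | C=CC(=O)OC(C)(C)C | starting material
11 | lithium dienolate of 9 (lithium 2-methylene-2H-pyran-4-olate) | [Li+].CCCC/C=C\CCCCCCCCCCCC1=CC([O-])=C(C(=O)OC)C(=C)O1 | intermediate
12 | Michael adduct, lithium tert-butyl ester enolate | [Li+].CCCC/C=C\CCCCCCCCCCCc1cc(=O)c(C(=O)OC)c(CCC=C([O-])OC(C)(C)C)o1 | intermediate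
13 | tert-butyl 2-[(Z)-heptadec-12-en-1-yl]-5-hydroxy-4-oxo-7,8-dihydro-4H-chromene-6-carboxylate | CCCC/C=C\CCCCCCCCCCCc1cc(=O)c2c(o1)CCC(C(=O)OC(C)(C)C)=C2O | intermediate
14 | 2-[(Z)-heptadec-12-en-1-yl]-5-hydroxy-4-oxo-7,8-dihydro-4H-chromene-6-carboxylic acid | CCCC/C=C\CCCCCCCCCCCc1cc(=O)c2c(o1)CCC(C(=O)O)=C2O | intermediate
15 | 2-[(Z)-heptadec-12-en-1-yl]-7,8-dihydro-4H-chromene-4,5(6H)-dione | CCCC/C=C\CCCCCCCCCCCc1cc(=O)c2c(o1)CCCC2=O | intermediate
16 | (5S)-2-[(Z)-heptadec-12-en-1-yl]-5-hydroxy-5,6,7,8-tetrahydro-4H-chromen-4-one | CCCC/C=C\CCCCCCCCCCCc1cc(=O)c2c(o1)CCC[C@@H]2O | target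

Total step count: 7. Longest linear sequence: 6 (steps 1, 2, 4, 5, 6, 7).

**Steps most likely to fail**

Step 5. Anionic oligomerisation of the acrylate may outrun ring closure. So may proton transfer from C8 to the first-formed ester enolate followed by a second Michael addition. The fallback sets out from 5 and comes back at 13. It brings in the C6–C7 unit before ring A is built, so that only a plain Dieckmann condensation remains.
- Commercial 5-tert-butoxy-5-oxopentanoic acid is activated with 1,1'-carbonyldiimidazole and condensed with KO2CCH2CO2Me, MgCl2 and Et3N (Masamune–Brooks reaction) to give 7-tert-butyl 1-methyl 3-oxoheptanedioate F1.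
- Pyrrolidine (toluene, Dean–Stark) converts it into 7-tert-butyl 1-methyl (E)-3-(pyrrolidin-1-yl)hept-2-enedioate F2.
- Heating with 5 as in step 4 (through 8) gives methyl 2-(4-tert-butoxy-4-oxobutyl)-6-[(Z)-heptadec-12-en-1-yl]-4-oxo-4H-pyran-3-carboxylate F3.
- KOtBu in THF at 0 °C then closes C5–C6 to 13.

Step 4. Acylation of the push–pull enamine may be too slow, so that the acylketene dimerises or is drained by the liberated amine. The fallback sets out from 2 and 6 and comes back at 9. It closes ring A by an oxa-Michael addition instead of a ketene reaction.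
- 1-(Trimethylsilyl)propyne is lithiated with n-BuLi (THF, −78 °C to 0 °C) and alkylated with 2 to give (Z)-trimethyl(nonadec-14-en-1-yn-1-yl)silane F4.
- CsF under CO2 in DMSO (desilylative carboxylation) gives (Z)-icos-15-en-2-ynoic acid F5.
- (COCl)2 with catalytic DMF gives (Z)-icos-15-en-2-ynoyl chloride F6.
- C-acylation of the magnesium enolate of 6 (MgCl2, pyridine, CH2Cl2, 0 °C) with F6 is followed in the same flask by 6-endo-dig addition of the acetyl enol oxygen to the ynone. This gives 9 with no amine present.

Step 7. Hydride transfer may be slow, because the ketone is deactivated as a vinylogous ester and crowded by the peri C4=O. Facial selectivity may also be poor. The fallback sets out from 15 and comes back at 16. It replaces catalyst-controlled reduction by reduction and enzymatic resolution.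
- Luche reduction (NaBH4, CeCl3·7H2O, MeOH, −20 °C) gives racemic 2-[(Z)-heptadec-12-en-1-yl]-5-hydroxy-5,6,7,8-tetrahydro-4H-chromen-4-one F7.
- Immobilised Candida antarctica lipase B with vinyl acetate in tert-butyl methyl ether should acylate the R enantiomer (Kazlauskas rule, as for 1-tetralol). This gives (5R)-2-[(Z)-heptadec-12-en-1-yl]-4-oxo-5,6,7,8-tetrahydro-4H-chromen-5-yl acetate F8.
- The unreacted S alcohol 16 is separated by chromatography.

**Further compounds**
F1 | step 5 | 7-tert-butyl 1-methyl 3-oxoheptanedioate | COC(=O)CC(=O)CCCC(=O)OC(C)(C)C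
F2 | step 5 | 7-tert-butyl 1-methyl (E)-3-(pyrrolidin-1-yl)hept-2-enedioate | COC(=O)/C=C(\CCCC(=O)OC(C)(C)C)N1CCCC1
F3 | step 5 | methyl 2-(4-tert-butoxy-4-oxobutyl)-6-[(Z)-heptadec-12-en-1-yl]-4-oxo-4H-pyran-3-carboxylate | CCCC/C=C\CCCCCCCCCCCc1cc(=O)c(C(=O)OC)c(CCCC(=O)OC(C)(C)C)o1
F4 | step 4 | (Z)-trimethyl(nonadec-14-en-1-yn-1-yl)silane | CCCC/C=C\CCCCCCCCCCCC#C[Si](C)(C)C
F5 | step 4 | (Z)-icos-15-en-2-ynoic acid | CCCC/C=C\CCCCCCCCCCCC#CC(=O)O
F6 | step 4 | (Z)-icos-15-en-2-ynoyl chloride | CCCC/C=C\CCCCCCCCCCCC#CC(=O)Cl
F7 | step 7 | racemic 2-[(Z)-heptadec-12-en-1-yl]-5-hydroxy-5,6,7,8-tetrahydro-4H-chromen-4-one | CCCC/C=C\CCCCCCCCCCCc1cc(=O)c2c(o1)CCCC2O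
F8 | step 7 | (5R)-2-[(Z)-heptadec-12-en-1-yl]-4-oxo-5,6,7,8-tetrahydro-4H-chromen-5-yl acetate | CCCC/C=C\CCCCCCCCCCCc1cc(=O)c2c(o1)CCC[C@H]2OC(C)=O
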